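Target **31** is a C3–C3′-linked bis-flavanone with both pyranone rings 2,3-cis and all four centers (R); the last operation is neutral hydrogenolysis of three benzyl ethers (30 → 31), so the cis centers never see acid or base.
Key disconnection: ring C of the 5,7-dihydroxy half (O1, C2, C3, C4, C4a, C8a) is traced back to the cis-β-lactone ring O1–C2–C3–C4 of **22**; forward, 3,5-bis(benzyloxy)benzyne inserts its two carbons (C8a, C4a) into the acyl C4–O1 bond (four- to six-membered ring expansion) and delivers ring A at the same time.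
Enabling feature: the ether oxygen O1 and the C4 carbonyl sit on adjacent ring-A carbons (C8a, C4a), and O5 on C5 flanks C4a; this is the footprint of a 3-alkoxyaryne, whose alkoxy group steers the oxygen nucleophile to C8a and the acyl group to C4a.
Lactone **22** comes from acid chloride **20** (as its ketene) and 4-methoxybenzaldehyde by an alkaloid-catalysed cis-selective [2+2] cycloaddition that sets C2 and C3; **20** already carries the finished 7-methoxy half, made one round earlier in the same way (lactone **14** + 3-benzyloxy-5-methoxybenzyne → **16**, then allyl → CH2COCl).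
Order of ring formation: oxetanone of 14 → rings C and A of the 7-methoxy half (step 6) → oxetanone of 22 (step 10) → rings C and A of the dihydroxy half (step 13).

Key step: step 13

Assumption: O-trimethylsilylquinine is taken to give the (3R,4R)-cis-lactone series in steps 5 and 10; if the opposite sense is found, O-trimethylsilylquinidine is used instead with no other change.
Notation: flavanone locants (O1, C2, C3, C4, C4a, C5–C8, C8a) are used; "half 1" is the 5-hydroxy-7-methoxy flavanone and "half 2" the 5,7-dihydroxy flavanone. Lactones 14 and 22 carry an ionisable 4-methoxybenzylic C–O bond and should be kept cold and used without storage.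

Step 1
Reactants: 1 2-(benzyloxy)-4-methoxybenzaldehyde
Product: 3 2-(benzyloxy)-4-methoxyphenol, via aryl formate 2 (not isolated)
Conditions: mCPBA, CH2Cl2, 0 °C → rt; then K2CO3 (cat.), MeOH, rt
Reagents that add atoms: 3-chloroperoxybenzoic acid OOC(=O)c1cccc(Cl)c1
Why: Dakin-type Baeyer–Villiger oxidation, in which the electron-rich 2,4-dioxygenated aryl group migrates in preference to hydrogen and the aryl formate is cleaved by mild methanolysis.

Step 2
Reactants: 3 2-(benzyloxy)-4-methoxyphenol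
Product: 4 2-(benzyloxy)-4-methoxyphenyl N-(propan-2-yl)carbamate
Conditions: i-PrNCO, Et3N (cat.), CH2Cl2, rt
Reagents that add atoms: isopropyl isocyanate CC(C)N=C=O
Why: Base-catalysed addition of the phenol to the isocyanate (carbamoylation) installs a group that directs ortho-metalation and is later removed under mild conditions.

Step 3
Reactants: 4 2-(benzyloxy)-4-methoxyphenyl N-(propan-2-yl)carbamate
Product: 8 2-(benzyloxy)-4-methoxy-6-(trimethylsilyl)phenyl N-(propan-2-yl)carbamate, via N-silyl carbamate 5 (not isolated), via aryllithium 6 (not isolated), via bis-silyl carbamate 7 (not isolated)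
Conditions: TMSOTf, TMEDA, Et2O, 0 °C → rt; n-BuLi, TMEDA, −78 °C; TMSCl, −78 °C → rt; aq. NaHSO4 work-up
Reagents that add atoms: chlorotrimethylsilane C[Si](C)(C)Cl
Why: Directed ortho-metalation: after in-situ N-silylation the O-carbamate directs lithiation to C6, the only free ortho position (the other bears the benzyloxy group), and the aryllithium is silylated; the N–Si bond is hydrolysed on work-up.

Step 4
Reactants: 8 2-(benzyloxy)-4-methoxy-6-(trimethylsilyl)phenyl N-(propan-2-yl)carbamate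
Product: 10 2-(benzyloxy)-4-methoxy-6-(trimethylsilyl)phenyl trifluoromethanesulfonate, via silylphenol 9 (not isolated)
Conditions: DBU, Et2NH, MeCN, 40 °C; then PhNTf2, rt
Reagents that add atoms: N-phenylbis(trifluoromethanesulfonimide) O=S(=O)(N(c1ccccc1)S(=O)(=O)C(F)(F)F)C(F)(F)F
Why: DBU induces E1cB loss of isopropyl isocyanate (scavenged by diethylamine as the urea) and the liberated phenoxide is triflated in the same pot, giving the 2-silylaryl triflate aryne precursor.

Step 5
Reactants: 11 pent-4-enoyl chloride; 12 4-methoxybenzaldehyde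
Product: 14 (3R,4R)-4-(4-methoxyphenyl)-3-(prop-2-en-1-yl)oxetan-2-one (cis), via allylketene 13 (not isolated)
Conditions: O-trimethylsilylquinine (10 mol %), LiClO4, i-Pr2NEt, CH2Cl2/Et2O, −78 °C
Reagents that add atoms: none
Why: Catalytic asymmetric ketene–aldehyde [2+2] cycloaddition: the amine base converts 11 into ketene 13, whose alkaloid-bound Z-ammonium enolate adds to the LiClO4-activated aldehyde through a closed transition state and lactonises, so the cinchona catalyst sets both new centers as the cis-(3R,4R) lactone.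

Step 6
Reactants: 14 (3R,4R)-4-(4-methoxyphenyl)-3-(prop-2-en-1-yl)oxetan-2-one; 10 2-(benzyloxy)-4-methoxy-6-(trimethylsilyl)phenyl trifluoromethanesulfonate
Product: 16 (2R,3R)-5-(benzyloxy)-7-methoxy-2-(4-methoxyphenyl)-3-(prop-2-en-1-yl)-2,3-dihydro-4H-chromen-4-one (2,3-cis), via aryne 15 (not isolated)
Conditions: KF, 18-crown-6, THF, 0 °C → rt
Reagents that add atoms: none
Why: Proposed new method: fluoride generates aryne 15, the lactone ring oxygen (directly, or as the alkoxide of the reversibly fluoride-opened acyl fluoride) adds to the aryne carbon meta to the benzyloxy group, and the aryl anion formed ortho to that group attacks the acyl carbon, so the aryne is inserted into the acyl–oxygen bond and the four-membered ring grows to the chromanone with both stereocenters retained (neither C2–O1 nor C3–C4 is broken); the closest known reaction types are aryne insertion into the N–C(=O) bond of azetidin-2-ones to give 2,3-dihydroquinolin-4-ones and the acyl-alkylation of β-ketoesters with arynes.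

Step 7
Reactants: 16 (2R,3R)-5-(benzyloxy)-7-methoxy-2-(4-methoxyphenyl)-3-(prop-2-en-1-yl)-2,3-dihydro-4H-chromen-4-one
Product: 18 2-[(2R,3R)-5-(benzyloxy)-7-methoxy-2-(4-methoxyphenyl)-4-oxo-3,4-dihydro-2H-chromen-3-yl]acetaldehyde, via diol 17 (not isolated)
Conditions: OsO4 (2 mol %), NaIO4, 2,6-lutidine, dioxane/H2O, rt
Reagents that add atoms: osmium tetroxide O=[Os](=O)(=O)=O; sodium periodate [Na+].[O-]I(=O)(=O)=O
Why: Lemieux–Johnson oxidation: OsO4 dihydroxylates only the terminal alkene and NaIO4 cleaves the diol under lutidine-buffered neutral conditions that leave the cis C2/C3 centers and the benzyl ether untouched.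

Step 8
Reactants: 18 2-[(2R,3R)-5-(benzyloxy)-7-methoxy-2-(4-methoxyphenyl)-4-oxo-3,4-dihydro-2H-chromen-3-yl]acetaldehyde
Product: 19 2-[(2R,3R)-5-(benzyloxy)-7-methoxy-2-(4-methoxyphenyl)-4-oxo-3,4-dihydro-2H-chromen-3-yl]acetic acid
Conditions: NaClO2, NaH2PO4, 2-methyl-2-butene, t-BuOH/H2O, 0 °C → rt
Reagents that add atoms: sodium chlorite [Na+].[O-]Cl=O
Why: Pinnick oxidation in phosphate buffer with a hypochlorite scavenger oxidises the aldehyde without enolising the ketone or chlorinating the electron-rich rings.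

Step 9
Reactants: 19 2-[(2R,3R)-5-(benzyloxy)-7-methoxy-2-(4-methoxyphenyl)-4-oxo-3,4-dihydro-2H-chromen-3-yl]acetic acid
Product: 20 2-[(2R,3R)-5-(benzyloxy)-7-methoxy-2-(4-methoxyphenyl)-4-oxo-3,4-dihydro-2H-chromen-3-yl]acetyl chloride
Conditions: (COCl)2, DMF (cat.), CH2Cl2, 0 °C → rt; concentrated and used crude
Reagents that add atoms: oxalyl chloride ClC(=O)C(Cl)=O
Why: Chloroiminium-catalysed acid chloride formation is base-free and gives only gaseous by-products, so the epimerisable C3 center is not exposed.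

Step 10
Reactants: 20 2-[(2R,3R)-5-(benzyloxy)-7-methoxy-2-(4-methoxyphenyl)-4-oxo-3,4-dihydro-2H-chromen-3-yl]acetyl chloride; 12 4-methoxybenzaldehyde
Product: 22 (3R,4R)-3-[(2R,3R)-5-(benzyloxy)-7-methoxy-2-(4-methoxyphenyl)-4-oxo-3,4-dihydro-2H-chromen-3-yl]-4-(4-methoxyphenyl)oxetan-2-one (cis lactone), via ketene 21 (not isolated)
Conditions: O-trimethylsilylquinine (20 mol %), LiClO4, i-Pr2NEt, CH2Cl2/Et2O, −78 → −40 °C
Reagents that add atoms: none
Why: Same catalytic asymmetric ketene–aldehyde [2+2] cycloaddition as step 5: the amine removes only the acyl chloride α-proton (the ketone α-proton is untouched), and the alkaloid-bound enolate of ketene 21 adds to the activated aldehyde under catalyst control, setting C2 and C3 of half 2 as the cis-(3R,4R) lactone irrespective of the two resident centers.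

Step 11
Reactants: 23 3,5-bis(benzyloxy)phenol
Product: 24 3,5-bis(benzyloxy)-2-bromophenol
Conditions: NBS, i-Pr2NH (cat.), CH2Cl2, −78 → 0 °C
Reagents that add atoms: N-bromosuccinimide BrN1C(=O)CCC1=O
Why: Amine-catalysed electrophilic bromination of a phenol occurs ortho to the free hydroxyl; the two ortho sites are equivalent and the site between the two benzyloxy groups is more hindered.

Step 12
Reactants: 24 3,5-bis(benzyloxy)-2-bromophenol
Product: 28 3,5-bis(benzyloxy)-2-(trimethylsilyl)phenyl trifluoromethanesulfonate, via silyl ether 25 (not isolated), via aryllithium 26 (not isolated), via lithium phenoxide 27 (not isolated)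
Conditions: HMDS, THF, 70 °C, then evaporation; n-BuLi, THF, −100 → −78 °C; Tf2O, −100 °C → rt
Reagents that add atoms: hexamethyldisilazane C[Si](C)(C)N[Si](C)(C)C; trifluoromethanesulfonic anhydride O=S(=O)(OS(=O)(=O)C(F)(F)F)C(F)(F)F
Why: O-silylation, bromine–lithium exchange and 1,3 O→C silyl migration (retro-Brook rearrangement) give the 2-silylphenoxide, which is triflated in situ.

Step 13
Reactants: 22 (3R,4R)-3-[(2R,3R)-5-(benzyloxy)-7-methoxy-2-(4-methoxyphenyl)-4-oxo-3,4-dihydro-2H-chromen-3-yl]-4-(4-methoxyphenyl)oxetan-2-one; 28 3,5-bis(benzyloxy)-2-(trimethylsilyl)phenyl trifluoromethanesulfonate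
Product: 30 (2R,2'R,3R,3'R)-5,5',7-tris(benzyloxy)-7'-methoxy-2,2'-bis(4-methoxyphenyl)-2,2',3,3'-tetrahydro-4H,4'H-[3,3'-bichromene]-4,4'-dione (both rings 2,3-cis), via aryne 29 (not isolated)
Conditions: KF, 18-crown-6, THF, 0 °C → rt (28 added slowly)
Reagents that add atoms: none
Why: Proposed new method: KF/18-crown-6 converts 28 into 3,5-bis(benzyloxy)benzyne 29, whose triple bond is distorted and polarised by the flanking 3-benzyloxy group so that a nucleophile enters at the carbon meta to it and the carbanion develops ortho to it, where the oxygen stabilises it inductively. The nucleophile is the ring oxygen O1 of the strained lactone (directly, or as the alkoxide released when fluoride adds reversibly to the lactone carbonyl); the resulting aryl anion at the future C4a attacks the acyl carbon C4 (4-exo-trig on the O-arylated lactone, or 6-exo-trig on the acyl fluoride in the relay variant), and collapse of the tetrahedral intermediate cleaves only the acyl C4–O1 bond, so the four-membered ring O1–C2–C3–C4 grows by the two aryne carbons into ring C. The closest known reaction types are the insertion of arynes into the N–C(=O) bond of azetidin-2-ones to give 2,3-dihydroquinolin-4-ones, the acyl-alkylation (C–C insertion) of cyclic β-ketoesters with 3,5-dioxygenated arynes, and the aryne coupling–cyclisation of salicylates to xanthones. No stereocenter is formed: C2 and C3 keep the cis-(2R,3R) arrangement fixed in 22 because neither the C2–O1 nor the C3–C4 bond is broken, and the two centers of half 1 are spectators. The step needs regioselectivity (O1 to C8a, acyl to C4a; secured by the 3-benzyloxy group, which ends as O5 peri to the new ketone), chemoselectivity for the lactone carbonyl over the flavanone ketone (secured by ring strain and the short intramolecular reach of the aryl anion), and survival of the ionisable 4-methoxybenzylic C–O bond (secured by the non-acidic, low-temperature medium).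

Step 14
Reactants: 30 (2R,2'R,3R,3'R)-5,5',7-tris(benzyloxy)-7'-methoxy-2,2'-bis(4-methoxyphenyl)-2,2',3,3'-tetrahydro-4H,4'H-[3,3'-bichromene]-4,4'-dione
Product: 31 (2R,2'R,3R,3'R)-5,5',7-trihydroxy-7'-methoxy-2,2'-bis(4-methoxyphenyl)-2,2',3,3'-tetrahydro-4H,4'H-[3,3'-bichromene]-4,4'-dione (target)
Conditions: H2 (1 atm), 10% Pd/C, EtOAc/THF, rt
Reagents that add atoms: none
Why: Heterogeneous hydrogenolysis cleaves the three O-benzyl groups under neutral conditions, so the 2,3-cis centers, the deactivated aryl ketones and the aryl methyl ethers should be untouched.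

Compound list
1 | 2-(benzyloxy)-4-methoxybenzaldehyde | O=Cc1ccc(OC)cc1OCc1ccccc1 | starting material
2 | 2-(benzyloxy)-4-methoxyphenyl formate | O=COc1ccc(OC)cc1OCc1ccccc1 | intermediate
3 | 2-(benzyloxy)-4-methoxyphenol | Oc1ccc(OC)cc1OCc1ccccc1 | intermediate
4 | 2-(benzyloxy)-4-methoxyphenyl N-(propan-2-yl)carbamate | CC(C)NC(=O)Oc1ccc(OC)cc1OCc1ccccc1 | intermediate
5 | 2-(benzyloxy)-4-methoxyphenyl N-(propan-2-yl)-N-(trimethylsilyl)carbamate | CC(C)N([Si](C)(C)C)C(=O)Oc1ccc(OC)cc1OCc1ccccc1 | intermediate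
6 | [3-(benzyloxy)-5-methoxy-2-{[(propan-2-yl)(trimethylsilyl)carbamoyl]oxy}phenyl]lithium | CC(C)N([Si](C)(C)C)C(=O)Oc1c([Li])cc(OC)cc1OCc1ccccc1 | intermediate
7 | 2-(benzyloxy)-4-methoxy-6-(trimethylsilyl)phenyl N-(propan-2-yl)-N-(trimethylsilyl)carbamate | CC(C)N([Si](C)(C)C)C(=O)Oc1c([Si](C)(C)C)cc(OC)cc1OCc1ccccc1 | intermediate
8 | 2-(benzyloxy)-4-methoxy-6-(trimethylsilyl)phenyl N-(propan-2-yl)carbamate | CC(C)NC(=O)Oc1c([Si](C)(C)C)cc(OC)cc1OCc1ccccc1 | intermediate
9 | 2-(benzyloxy)-4-methoxy-6-(trimethylsilyl)phenol (present as its DBU-H phenoxide) | Oc1c([Si](C)(C)C)cc(OC)cc1OCc1ccccc1 | intermediate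
10 | 2-(benzyloxy)-4-methoxy-6-(trimethylsilyl)phenyl trifluoromethanesulfonate | O=S(=O)(Oc1c([Si](C)(C)C)cc(OC)cc1OCc1ccccc1)C(F)(F)F | intermediate
11 | pent-4-enoyl chloride | C=CCCC(=O)Cl | starting material
12 | 4-methoxybenzaldehyde | COc1ccc(C=O)cc1 | starting material
13 | penta-1,4-dien-1-one (allylketene) | C=CCC=C=O | intermediate
14 | (3R,4R)-4-(4-methoxyphenyl)-3-(prop-2-en-1-yl)oxetan-2-one | C=CC[C@H]1C(=O)O[C@H]1c1ccc(OC)cc1 | intermediate
15 | 3-(benzyloxy)-5-methoxybenzyne | COC1=CC#CC(OCc2ccccc2)=C1 | intermediate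
16 | (2R,3R)-5-(benzyloxy)-7-methoxy-2-(4-methoxyphenyl)-3-(prop-2-en-1-yl)-2,3-dihydro-4H-chromen-4-one | C=CC[C@H]1C(=O)c2c(OCc3ccccc3)cc(OC)cc2O[C@H]1c1ccc(OC)cc1 | intermediate
17 | (2R,3R)-5-(benzyloxy)-3-(2,3-dihydroxypropyl)-7-methoxy-2-(4-methoxyphenyl)-2,3-dihydro-4H-chromen-4-one (both carbinol epimers) | OCC(O)C[C@H]1C(=O)c2c(OCc3ccccc3)cc(OC)cc2O[C@H]1c1ccc(OC)cc1 | intermediate
18 | 2-[(2R,3R)-5-(benzyloxy)-7-methoxy-2-(4-methoxyphenyl)-4-oxo-3,4-dihydro-2H-chromen-3-yl]acetaldehyde | O=CC[C@H]1C(=O)c2c(OCc3ccccc3)cc(OC)cc2O[C@H]1c1ccc(OC)cc1 | intermediate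
19 | 2-[(2R,3R)-5-(benzyloxy)-7-methoxy-2-(4-methoxyphenyl)-4-oxo-3,4-dihydro-2H-chromen-3-yl]acetic acid | OC(=O)C[C@H]1C(=O)c2c(OCc3ccccc3)cc(OC)cc2O[C@H]1c1ccc(OC)cc1 | intermediate
20 | 2-[(2R,3R)-5-(benzyloxy)-7-methoxy-2-(4-methoxyphenyl)-4-oxo-3,4-dihydro-2H-chromen-3-yl]acetyl chloride | ClC(=O)C[C@H]1C(=O)c2c(OCc3ccccc3)cc(OC)cc2O[C@H]1c1ccc(OC)cc1 | intermediate
21 | 2-[(2R,3R)-5-(benzyloxy)-7-methoxy-2-(4-methoxyphenyl)-4-oxo-3,4-dihydro-2H-chromen-3-yl]ethen-1-one (ketene) | O=C=C[C@H]1C(=O)c2c(OCc3ccccc3)cc(OC)cc2O[C@H]1c1ccc(OC)cc1 | intermediate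
22 | (3R,4R)-3-[(2R,3R)-5-(benzyloxy)-7-methoxy-2-(4-methoxyphenyl)-4-oxo-3,4-dihydro-2H-chromen-3-yl]-4-(4-methoxyphenyl)oxetan-2-one | COc1ccc([C@@H]2OC(=O)[C@@H]2[C@H]2C(=O)c3c(OCc4ccccc4)cc(OC)cc3O[C@H]2c2ccc(OC)cc2)cc1 | intermediate
23 | 3,5-bis(benzyloxy)phenol | Oc1cc(OCc2ccccc2)cc(OCc2ccccc2)c1 | starting material
24 | 3,5-bis(benzyloxy)-2-bromophenol | Oc1cc(OCc2ccccc2)cc(OCc2ccccc2)c1Br | intermediate
25 | {[3,5-bis(benzyloxy)-2-bromophenyl]oxy}trimethylsilane | C[Si](C)(C)Oc1cc(OCc2ccccc2)cc(OCc2ccccc2)c1Br | intermediate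
26 | {2,4-bis(benzyloxy)-6-[(trimethylsilyl)oxy]phenyl}lithium | C[Si](C)(C)Oc1cc(OCc2ccccc2)cc(OCc2ccccc2)c1[Li] | intermediate
27 | lithium 3,5-bis(benzyloxy)-2-(trimethylsilyl)phenoxide | [Li+].[O-]c1cc(OCc2ccccc2)cc(OCc2ccccc2)c1[Si](C)(C)C | intermediate
28 | 3,5-bis(benzyloxy)-2-(trimethylsilyl)phenyl trifluoromethanesulfonate | O=S(=O)(Oc1cc(OCc2ccccc2)cc(OCc2ccccc2)c1[Si](C)(C)C)C(F)(F)F | intermediate
29 | 3,5-bis(benzyloxy)benzyne | C1#CC(OCc2ccccc2)=CC(OCc2ccccc2)=C1 | intermediate
30 | (2R,2'R,3R,3'R)-5,5',7-tris(benzyloxy)-7'-methoxy-2,2'-bis(4-methoxyphenyl)-2,2',3,3'-tetrahydro-4H,4'H-[3,3'-bichromene]-4,4'-dione | COc1ccc([C@@H]2Oc3cc(OCc4ccccc4)cc(OCc4ccccc4)c3C(=O)[C@@H]2[C@H]2C(=O)c3c(OCc4ccccc4)cc(OC)cc3O[C@H]2c2ccc(OC)cc2)cc1 | intermediate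
31 | (2R,2'R,3R,3'R)-5,5',7-trihydroxy-7'-methoxy-2,2'-bis(4-methoxyphenyl)-2,2',3,3'-tetrahydro-4H,4'H-[3,3'-bichromene]-4,4'-dione | COc1ccc([C@@H]2Oc3cc(O)cc(O)c3C(=O)[C@@H]2[C@H]2C(=O)c3c(O)cc(OC)cc3O[C@H]2c2ccc(OC)cc2)cc1 | target

Total step count: 14.
Longest linear sequence: 11 steps (steps 1, 2, 3, 4, 6, 7, 8, 9, 10, 13, 14; from 1 to 31).

Steps most likely to fail

Step 13 (proposed new method). What may go wrong: fluoride-induced ring opening or β-elimination of lactone 22 before it meets the aryne; heterolysis of the 4-methoxybenzylic C2–O1 bond, leading to decarboxylation or, if the carbonyl oxygen rather than O1 attacks the aryne, to loss of the C2 configuration; and capture of the aryne by fluoride or by itself faster than by the weakly nucleophilic lactone. Fallback with known chemistry (organolithium acylation by a β-lactone, then intramolecular SNAr etherification), setting out from 22 and coming back at 30: commercial 5-fluorobenzene-1,3-diol is benzylated (BnBr, K2CO3, DMF) to 1,3-bis(benzyloxy)-5-fluorobenzene F1, which is brominated (NBS, MeCN, 0 °C) ortho to fluorine and para to one benzyloxy group to give 1,5-bis(benzyloxy)-2-bromo-3-fluorobenzene F2. Bromine–lithium exchange (n-BuLi, THF, −78 °C) gives [2,4-bis(benzyloxy)-6-fluorophenyl]lithium F3, which is acylated at −78 °C by the strained lactone carbonyl of 22 (acyl–oxygen cleavage; the hindered, electron-rich flavanone ketone should react more slowly) to give the β-hydroxy ketone (2R,3R)-5-(benzyloxy)-3-{(2R,3R)-1-[2,4-bis(benzyloxy)-6-fluorophenyl]-3-hydroxy-3-(4-methoxyphenyl)-1-oxopropan-2-yl}-7-methoxy-2-(4-methoxyphenyl)-2,3-dihydro-4H-chromen-4-one F4. Cs2CO3 in DMF at 0 °C then closes ring C by displacement of the ortho-fluorine by the C2 alkoxide, with retention at C2, to give 30.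

Step 6 (proposed new method). What may go wrong: the same processes as in step 13, here on the less hindered lactone 14, plus an ene reaction of the aryne with the allyl group. Fallback with known chemistry, setting out from 14 and coming back at 16: commercial 1-fluoro-3,5-dimethoxybenzene is brominated (NBS, MeCN) to 2-bromo-1-fluoro-3,5-dimethoxybenzene F5 and converted (n-BuLi, THF, −78 °C) into (2-fluoro-4,6-dimethoxyphenyl)lithium F6, which opens lactone 14 at the acyl carbon to give (2R)-1-(2-fluoro-4,6-dimethoxyphenyl)-2-[(R)-hydroxy(4-methoxyphenyl)methyl]pent-4-en-1-one F7. Intramolecular SNAr (Cs2CO3, DMF, 0 °C) gives (2R,3R)-5,7-dimethoxy-2-(4-methoxyphenyl)-3-(prop-2-en-1-yl)-2,3-dihydro-4H-chromen-4-one F8. Chelation-controlled cleavage of only the 5-methyl ether (BCl3, CH2Cl2, −78 °C) gives (2R,3R)-5-hydroxy-7-methoxy-2-(4-methoxyphenyl)-3-(prop-2-en-1-yl)-2,3-dihydro-4H-chromen-4-one F9, and base-free benzylation (benzyl 2,2,2-trichloroacetimidate, TfOH cat.) returns 16.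

Step 10. What may go wrong: slow cycloaddition of the bulky α-branched ketene with an electron-rich aldehyde, so that ketene dimerisation wins; mismatched double stereodifferentiation that erodes the cis-(3R,4R) selectivity; and Lewis-acid-induced ionisation of product 22. Fallback (auxiliary-controlled syn-aldol, then lactonisation by carboxyl activation), setting out from 20 and coming back at 22: 20 acylates lithiated (R)-4-benzyl-1,3-oxazolidin-2-one (n-BuLi, THF, −78 °C) to give (4R)-4-benzyl-3-{2-[(2R,3R)-5-(benzyloxy)-7-methoxy-2-(4-methoxyphenyl)-4-oxo-3,4-dihydro-2H-chromen-3-yl]acetyl}-1,3-oxazolidin-2-one F10. Boron-mediated soft enolisation at the chelated imide methylene (Bu2BOTf, i-Pr2NEt, CH2Cl2, −78 °C; the tertiary, hindered ketone α-position should not compete) and addition to 12 gives the syn-aldol adduct (4R)-4-benzyl-3-{(2R,3R)-2-[(2R,3R)-5-(benzyloxy)-7-methoxy-2-(4-methoxyphenyl)-4-oxo-3,4-dihydro-2H-chromen-3-yl]-3-hydroxy-3-(4-methoxyphenyl)propanoyl}-1,3-oxazolidin-2-one F11. LiOH/H2O2 (THF/H2O, 0 °C) removes the auxiliary to give (2R,3R)-2-[(2R,3R)-5-(benzyloxy)-7-methoxy-2-(4-methoxyphenyl)-4-oxo-3,4-dihydro-2H-chromen-3-yl]-3-hydroxy-3-(4-methoxyphenyl)propanoic acid F12, and PhSO2Cl in pyridine at 0 °C lactonises it with retention at the carbinol carbon to 22.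

Further compounds
F1 | step 13 | 1,3-bis(benzyloxy)-5-fluorobenzene | Fc1cc(OCc2ccccc2)cc(OCc2ccccc2)c1
F2 | step 13 | 1,5-bis(benzyloxy)-2-bromo-3-fluorobenzene | Fc1cc(OCc2ccccc2)cc(OCc2ccccc2)c1Br
F3 | step 13 | [2,4-bis(benzyloxy)-6-fluorophenyl]lithium | [Li]c1c(F)cc(OCc2ccccc2)cc1OCc1ccccc1
F4 | step 13 | (2R,3R)-5-(benzyloxy)-3-{(2R,3R)-1-[2,4-bis(benzyloxy)-6-fluorophenyl]-3-hydroxy-3-(4-methoxyphenyl)-1-oxopropan-2-yl}-7-methoxy-2-(4-methoxyphenyl)-2,3-dihydro-4H-chromen-4-one | COc1ccc([C@H](O)[C@H](C(=O)c3c(F)cc(OCc5ccccc5)cc3OCc3ccccc3)[C@H]2C(=O)c3c(OCc4ccccc4)cc(OC)cc3O[C@H]2c2ccc(OC)cc2)cc1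
F5 | step 6 | 2-bromo-1-fluoro-3,5-dimethoxybenzene | COc1cc(F)c(Br)c(OC)c1
F6 | step 6 | (2-fluoro-4,6-dimethoxyphenyl)lithium | [Li]c1c(F)cc(OC)cc1OC
F7 | step 6 | (2R)-1-(2-fluoro-4,6-dimethoxyphenyl)-2-[(R)-hydroxy(4-methoxyphenyl)methyl]pent-4-en-1-one | C=CC[C@@H](C(=O)c1c(F)cc(OC)cc1OC)[C@@H](O)c1ccc(OC)cc1
F8 | step 6 | (2R,3R)-5,7-dimethoxy-2-(4-methoxyphenyl)-3-(prop-2-en-1-yl)-2,3-dihydro-4H-chromen-4-one | C=CC[C@H]1C(=O)c2c(OC)cc(OC)cc2O[C@H]1c1ccc(OC)cc1
F9 | step 6 | (2R,3R)-5-hydroxy-7-methoxy-2-(4-methoxyphenyl)-3-(prop-2-en-1-yl)-2,3-dihydro-4H-chromen-4-one | C=CC[C@H]1C(=O)c2c(O)cc(OC)cc2O[C@H]1c1ccc(OC)cc1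
F10 | step 10 | (4R)-4-benzyl-3-{2-[(2R,3R)-5-(benzyloxy)-7-methoxy-2-(4-methoxyphenyl)-4-oxo-3,4-dihydro-2H-chromen-3-yl]acetyl}-1,3-oxazolidin-2-one | O=C1OC[C@@H](Cc2ccccc2)N1C(=O)C[C@H]1C(=O)c2c(OCc3ccccc3)cc(OC)cc2O[C@H]1c1ccc(OC)cc1
F11 | step 10 | (4R)-4-benzyl-3-{(2R,3R)-2-[(2R,3R)-5-(benzyloxy)-7-methoxy-2-(4-methoxyphenyl)-4-oxo-3,4-dihydro-2H-chromen-3-yl]-3-hydroxy-3-(4-methoxyphenyl)propanoyl}-1,3-oxazolidin-2-one | O=C1OC[C@@H](Cc2ccccc2)N1C(=O)[C@@H]([C@@H](O)c1ccc(OC)cc1)[C@H]1C(=O)c2c(OCc3ccccc3)cc(OC)cc2O[C@H]1c1ccc(OC)cc1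
F12 | step 10 | (2R,3R)-2-[(2R,3R)-5-(benzyloxy)-7-methoxy-2-(4-methoxyphenyl)-4-oxo-3,4-dihydro-2H-chromen-3-yl]-3-hydroxy-3-(4-methoxyphenyl)propanoic acid | OC(=O)[C@@H]([C@@H](O)c1ccc(OC)cc1)[C@H]1C(=O)c2c(OCc3ccccc3)cc(OC)cc2O[C@H]1c1ccc(OC)cc1
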